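**Strategy.** Ring B (the cyclohexane that carries the exocyclic methylene; labdane numbering) is closed by a biomimetic radical cyclisation. The C20 oxygen on the quaternary ring-fusion carbon C10 and the exocyclic C8=C17 alkene, linked through the C9–C10 bond, are the footprint of a titanocene-mediated epoxide opening, alkene addition and β-hydride loss. The precursor is a ring-A spiro-epoxide (C10–O–C20) whose C5 carries an (E)-trisubstituted homoallylic chain. One operation forms C9–C10, sets C9 and C10, frees the C20 hydroxyl and creates the methylene. C5 is set by a copper-mediated conjugate addition directed by a CBS-derived carbinol. C4 is methylated afterwards under control of the new angular group. The butenolide is attached ready-made by Negishi coupling.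

Key step: step 10

Remark: atom labels C1–C20 follow labdane numbering (ring A = C1–C5, C10; ring B = C5–C10); compounds 1, 4 and 22 are taken as purchasable; the spiro carbon of 15 is left undefined because both epimers give the same radical.

**Step 1**
Reactants: 1 methyl 3-oxocyclohex-1-ene-1-carboxylate
Product: 2 methyl (3S)-3-hydroxycyclohex-1-ene-1-carboxylate
Conditions: (R)-2-methyl-CBS-oxazaborolidine (10 mol%), catecholborane, toluene, −78 °C
Reagents that add atoms: none
Why: Corey–Bakshi–Shibata reduction is 1,2-selective for enones, and with the ester-bearing alkenyl arm as the large group the (R)-catalyst should give the (S)-carbinol (the future C10), which serves as control element for C5.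

**Step 2**
Reactants: 2 methyl (3S)-3-hydroxycyclohex-1-ene-1-carboxylate
Product: 3 methyl (3S)-3-[(tert-butyldimethylsilyl)oxy]cyclohex-1-ene-1-carboxylate
Conditions: TBSCl, imidazole, DMF, rt
Reagents that add atoms: tert-butyldimethylsilyl chloride, CC(C)(C)[Si](C)(C)Cl
Why: Routine silylation of the secondary allylic alcohol; the bulky silyl ether later shields its face of the enoate.

**Step 3**
Reactants: 4 tert-butyl(but-3-yn-1-yloxy)dimethylsilane
Product: 7 (3E)-6-[(tert-butyldimethylsilyl)oxy]-4-methylhex-3-en-1-ol, via alkenylalane 5 (not isolated), via lithium alanate 6 (not isolated)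
Conditions: Me3Al, Cp2ZrCl2 (20 mol%), CH2Cl2, 0 °C → rt; n-BuLi, THF/hexane, −30 °C; oxirane, −30 °C → rt; aq. HCl
Reagents that add atoms: trimethylaluminium, C[Al](C)C; oxirane, C1CO1
Why: Zirconium-catalysed carboalumination adds methyl and aluminium syn across the terminal alkyne (methyl to the internal carbon), which fixes the E trisubstituted alkene, and the derived alanate opens oxirane with retention of alkene geometry.

**Step 4**
Reactants: 7 (3E)-6-[(tert-butyldimethylsilyl)oxy]-4-methylhex-3-en-1-ol
Product: 8 tert-butyl{[(3E)-6-chloro-3-methylhex-3-en-1-yl]oxy}dimethylsilane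
Conditions: NCS, PPh3, CH2Cl2, 0 °C → rt
Reagents that add atoms: N-chlorosuccinimide, O=C1CCC(=O)N1Cl
Why: Appel-type chlorination of the primary alcohol (SN2 on the oxyphosphonium ion); silyl ether and alkene are untouched.

**Step 5**
Reactants: 8 tert-butyl{[(3E)-6-chloro-3-methylhex-3-en-1-yl]oxy}dimethylsilane
Product: 9 (3E)-1-bromo-6-chloro-3-methylhex-3-ene
Conditions: Ph3PBr2, CH2Cl2, rt
Reagents that add atoms: dibromotriphenylphosphorane, BrP(Br)(c1ccccc1)(c1ccccc1)c1ccccc1
Why: Dibromotriphenylphosphorane converts a primary silyl ether directly into the bromide under neutral conditions (silyl transfer to bromide, SN2 at carbon), leaving the primary chloride in place.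

**Step 6**
Reactants: 3 methyl (3S)-3-[(tert-butyldimethylsilyl)oxy]cyclohex-1-ene-1-carboxylate; 9 (3E)-1-bromo-6-chloro-3-methylhex-3-ene
Product: 12 methyl (1R,2S,3S)-3-[(tert-butyldimethylsilyl)oxy]-2-[(3E)-6-chloro-3-methylhex-3-en-1-yl]cyclohexane-1-carboxylate, via Grignard reagent 10 (not isolated), via silyl ketene acetal 11 (not isolated)
Conditions: 9, Mg, THF, rt; then 3, CuBr·SMe2 (10 mol%), TMSCl, THF, −78 → −30 °C; aq. HCl; then NaOMe (cat.), MeOH, rt
Reagents that add atoms: none
Why: Copper-catalysed, TMSCl-accelerated conjugate addition of the Grignard reagent (formed selectively at the C–Br bond) should occur anti to the adjacent silyloxy group, which sets C5, and methoxide then epimerises C4 to the all-equatorial isomer with the ester trans to the chain.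

**Step 7**
Reactants: 12 methyl (1R,2S,3S)-3-[(tert-butyldimethylsilyl)oxy]-2-[(3E)-6-chloro-3-methylhex-3-en-1-yl]cyclohexane-1-carboxylate
Product: 13 methyl (1R,2S,3S)-2-[(3E)-6-chloro-3-methylhex-3-en-1-yl]-3-hydroxycyclohexane-1-carboxylate
Conditions: HF·pyridine, THF, 0 °C → rt
Reagents that add atoms: none
Why: Acidic fluoride desilylation avoids an alkoxide that could lactonise onto the cis-1,3 ester; no stereocenter is touched.

**Step 8**
Reactants: 13 methyl (1R,2S,3S)-2-[(3E)-6-chloro-3-methylhex-3-en-1-yl]-3-hydroxycyclohexane-1-carboxylate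
Product: 14 methyl (1R,2S)-2-[(3E)-6-chloro-3-methylhex-3-en-1-yl]-3-oxocyclohexane-1-carboxylate
Conditions: Dess–Martin periodinane, NaHCO3, CH2Cl2, 0 °C → rt
Reagents that add atoms: none
Why: Buffered Dess–Martin oxidation is neutral, so the now α-keto stereocenter C5 (trans to the ester) should not epimerise.

**Step 9**
Reactants: 14 methyl (1R,2S)-2-[(3E)-6-chloro-3-methylhex-3-en-1-yl]-3-oxocyclohexane-1-carboxylate
Product: 15 methyl (4S,5R)-4-[(3E)-6-chloro-3-methylhex-3-en-1-yl]-1-oxaspiro[2.5]octane-5-carboxylate (both epimers at the spiro carbon)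
Conditions: Me3S+ I−, KN(SiMe3)2 (slight deficit), THF, −10 → 0 °C
Reagents that add atoms: trimethylsulfonium iodide, C[S+](C)C.[I-]
Why: Corey–Chaykovsky epoxidation installs C20; the ylide is too weak a base to enolise the ketone, so C5 is kept, and the configuration of the spiro carbon is irrelevant because it becomes a radical centre in step 10.

**Step 10**
Reactants: 15 methyl (4S,5R)-4-[(3E)-6-chloro-3-methylhex-3-en-1-yl]-1-oxaspiro[2.5]octane-5-carboxylate
Product: 17 methyl (1R,4aR,5S,8aS)-5-(2-chloroethyl)-4a-(hydroxymethyl)-6-methylidenedecahydronaphthalene-1-carboxylate, via trimethylsilyl ether 16 (not isolated)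
Conditions: Cp2TiCl2 (20 mol%), Mn dust, TMSCl, 2,4,6-collidine, THF (0.02 M), rt; then 1 M HCl
Reagents that add atoms: none
Why: Cp2TiCl (trivalent titanium, formed from Cp2TiCl2 and Mn) opens the spiro-epoxide homolytically at the more substituted C–O bond to give the tertiary C10 radical with C20 as CH2OTi; this adds to C9 of the (E)-trisubstituted alkene, and the resulting tertiary C8 radical is captured by a second Cp2TiCl and loses a C17 hydrogen (β-hydride elimination) to leave the exocyclic C8=C17 alkene, while TMSCl/collidine release the oxygen as silyl ether 16 and Mn returns titanium to the trivalent state. The closest known reaction type is the Nugent–RajanBabu epoxide opening as used in titanocene-catalysed radical cyclisations of epoxypolyprenes, here with the epoxide exocyclic on C10 so that the oxygen ends on C20. Ring B closes 6-endo-trig through a chair transition state. C10: both epoxide epimers give the same planar radical, and the new bond should form equatorially on ring A (C5 chain equatorial, chair–chair arrangement), so that CH2O becomes axial and trans to H5; C9: the E geometry places C11 equatorial, so that 9-H is trans-diaxial to C20. The step needs 6-endo over 5-exo closure, secured by the methyl on C8 (attack at the less substituted C9 gives a tertiary radical); cyclisation ahead of reduction of the C10 radical, secured by the low stationary concentration of trivalent titanium; and exocyclic termination, the usual outcome of titanium-mediated hydrogen loss; ester and alkyl chloride are inert, and the equatorial ester cannot lactonise onto the axial CH2OH.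

**Step 11**
Reactants: 17 methyl (1R,4aR,5S,8aS)-5-(2-chloroethyl)-4a-(hydroxymethyl)-6-methylidenedecahydronaphthalene-1-carboxylate
Product: 20 methyl (1S,4aS,5S,8aR)-4a-(acetoxymethyl)-5-(2-chloroethyl)-1-methyl-6-methylidenedecahydronaphthalene-1-carboxylate, via dilithium alkoxide enolate 18 (not isolated), via lithium alkoxide 19 (not isolated)
Conditions: LiN(iPr)2 (2.5 equiv), THF/DMPU, −78 → −30 °C; MeI, −78 °C; then Ac2O, −78 °C → rt
Reagents that add atoms: iodomethane, CI; acetic anhydride, CC(=O)OC(C)=O
Why: Two equivalents of amide base give the C20 alkoxide and the C4 ester enolate; methyl iodide should attack the exocyclic enolate from the equatorial α face because the axial C10–CH2OLi group shields the β face (the usual outcome of enolate alkylation in 4-carboalkoxy decalins with an axial C10 substituent), which sets C4 with the ester axial, and acetic anhydride then acylates the alkoxide before it can attack the now cis ester.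

**Step 12**
Reactants: 20 methyl (1S,4aS,5S,8aR)-4a-(acetoxymethyl)-5-(2-chloroethyl)-1-methyl-6-methylidenedecahydronaphthalene-1-carboxylate
Product: 21 methyl (1S,4aS,5S,8aR)-4a-(acetoxymethyl)-5-(2-iodoethyl)-1-methyl-6-methylidenedecahydronaphthalene-1-carboxylate
Conditions: NaI, acetone, reflux
Reagents that add atoms: sodium iodide, [Na+].[I-]
Why: Finkelstein exchange at the unhindered primary chloride, driven by precipitation of NaCl; esters and alkene are inert.

**Step 13**
Reactants: 21 methyl (1S,4aS,5S,8aR)-4a-(acetoxymethyl)-5-(2-iodoethyl)-1-methyl-6-methylidenedecahydronaphthalene-1-carboxylate; 22 3-bromofuran-2(5H)-one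
Product: 24 methyl (1S,4aS,5S,8aR)-4a-(acetoxymethyl)-1-methyl-6-methylidene-5-[2-(2-oxo-2,5-dihydrofuran-3-yl)ethyl]decahydronaphthalene-1-carboxylate, via alkylzinc iodide 23 (not isolated)
Conditions: Zn dust, LiCl, THF, 35 °C; then 22, Pd(OAc)2 (2 mol%), SPhos (4 mol%), THF, rt
Reagents that add atoms: none
Why: Zinc inserts into the primary C–I bond and the alkylzinc iodide undergoes Negishi coupling with the C–Br bond of 22 at zerovalent palladium, which joins C12 to the α-carbon of the preformed butenolide without closing a ring; ester, acetate and the 1,1-disubstituted alkene are tolerated and no stereocenter is affected.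

**Compound list**

1 | methyl 3-oxocyclohex-1-ene-1-carboxylate | COC(=O)C1=CC(=O)CCC1 | starting material
2 | methyl (3S)-3-hydroxycyclohex-1-ene-1-carboxylate | COC(=O)C1=C[C@@H](O)CCC1 | intermediate
3 | methyl (3S)-3-[(tert-butyldimethylsilyl)oxy]cyclohex-1-ene-1-carboxylate | COC(=O)C1=C[C@@H](O[Si](C)(C)C(C)(C)C)CCC1 | intermediate
4 | tert-butyl(but-3-yn-1-yloxy)dimethylsilane | C#CCCO[Si](C)(C)C(C)(C)C | starting material
5 | {(1E)-4-[(tert-butyldimethylsilyl)oxy]-2-methylbut-1-en-1-yl}dimethylaluminium | C[Al](C)/C=C(C)/CCO[Si](C)(C)C(C)(C)C | intermediate (not isolated)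
6 | lithium butyl{(1E)-4-[(tert-butyldimethylsilyl)oxy]-2-methylbut-1-en-1-yl}dimethylaluminate | [Li+].CCCC[Al-](C)(C)/C=C(C)/CCO[Si](C)(C)C(C)(C)C | intermediate (not isolated)
7 | (3E)-6-[(tert-butyldimethylsilyl)oxy]-4-methylhex-3-en-1-ol | OCC/C=C(C)/CCO[Si](C)(C)C(C)(C)C | intermediate
8 | tert-butyl{[(3E)-6-chloro-3-methylhex-3-en-1-yl]oxy}dimethylsilane | ClCC/C=C(C)/CCO[Si](C)(C)C(C)(C)C | intermediate
9 | (3E)-1-bromo-6-chloro-3-methylhex-3-ene | ClCC/C=C(C)/CCBr | intermediate
10 | [(3E)-6-chloro-3-methylhex-3-en-1-yl]magnesium bromide | ClCC/C=C(C)/CC[Mg]Br | intermediate (not isolated)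
11 | methyl trimethylsilyl ketene acetal of 12 | ClCC/C=C(C)/CC[C@@H]1[C@@H](O[Si](C)(C)C(C)(C)C)CCCC1=C(OC)O[Si](C)(C)C | intermediate (not isolated)
12 | methyl (1R,2S,3S)-3-[(tert-butyldimethylsilyl)oxy]-2-[(3E)-6-chloro-3-methylhex-3-en-1-yl]cyclohexane-1-carboxylate | ClCC/C=C(C)/CC[C@@H]1[C@@H](O[Si](C)(C)C(C)(C)C)CCC[C@H]1C(=O)OC | intermediate
13 | methyl (1R,2S,3S)-2-[(3E)-6-chloro-3-methylhex-3-en-1-yl]-3-hydroxycyclohexane-1-carboxylate | ClCC/C=C(C)/CC[C@@H]1[C@@H](O)CCC[C@H]1C(=O)OC | intermediate
14 | methyl (1R,2S)-2-[(3E)-6-chloro-3-methylhex-3-en-1-yl]-3-oxocyclohexane-1-carboxylate | ClCC/C=C(C)/CC[C@@H]1C(=O)CCC[C@H]1C(=O)OC | intermediate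
15 | methyl (4S,5R)-4-[(3E)-6-chloro-3-methylhex-3-en-1-yl]-1-oxaspiro[2.5]octane-5-carboxylate (both spiro epimers) | ClCC/C=C(C)/CC[C@@H]1C2(CO2)CCC[C@H]1C(=O)OC | intermediate
16 | methyl (1R,4aR,5S,8aS)-5-(2-chloroethyl)-6-methylidene-4a-{[(trimethylsilyl)oxy]methyl}decahydronaphthalene-1-carboxylate | C=C1CC[C@@H]2[C@](CO[Si](C)(C)C)(CCC[C@H]2C(=O)OC)[C@H]1CCCl | intermediate (not isolated)
17 | methyl (1R,4aR,5S,8aS)-5-(2-chloroethyl)-4a-(hydroxymethyl)-6-methylidenedecahydronaphthalene-1-carboxylate | C=C1CC[C@@H]2[C@](CO)(CCC[C@H]2C(=O)OC)[C@H]1CCCl | intermediate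
18 | dilithium alkoxide ester enolate of 17 | C=C1CC[C@@H]2[C@](CO[Li])(CCCC2=C(OC)O[Li])[C@H]1CCCl | intermediate (not isolated)
19 | lithium alkoxide of the C4-methylated hydroxy ester | C=C1CC[C@@H]2[C@](CO[Li])(CCC[C@]2(C)C(=O)OC)[C@H]1CCCl | intermediate (not isolated)
20 | methyl (1S,4aS,5S,8aR)-4a-(acetoxymethyl)-5-(2-chloroethyl)-1-methyl-6-methylidenedecahydronaphthalene-1-carboxylate | C=C1CC[C@@H]2[C@](COC(C)=O)(CCC[C@]2(C)C(=O)OC)[C@H]1CCCl | intermediate
21 | methyl (1S,4aS,5S,8aR)-4a-(acetoxymethyl)-5-(2-iodoethyl)-1-methyl-6-methylidenedecahydronaphthalene-1-carboxylate | C=C1CC[C@@H]2[C@](COC(C)=O)(CCC[C@]2(C)C(=O)OC)[C@H]1CCI | intermediate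
22 | 3-bromofuran-2(5H)-one | O=C1OCC=C1Br | starting material
23 | alkylzinc iodide from 21 | C=C1CC[C@@H]2[C@](COC(C)=O)(CCC[C@]2(C)C(=O)OC)[C@H]1CC[Zn]I | intermediate (not isolated)
24 | methyl (1S,4aS,5S,8aR)-4a-(acetoxymethyl)-1-methyl-6-methylidene-5-[2-(2-oxo-2,5-dihydrofuran-3-yl)ethyl]decahydronaphthalene-1-carboxylate | C=C1CC[C@@H]2[C@](COC(C)=O)(CCC[C@]2(C)C(=O)OC)[C@H]1CCC1=CCOC1=O | target

**Step count.** Total: 13 steps. Longest linear sequence: 11 steps (steps 3–13, from 4).

**Steps most likely to fail**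

Step 10. The C10 radical may be reduced or eliminated by a second equivalent of trivalent titanium before it closes the ring (deoxygenation or allylic alcohol formation), the new bond may form on the axial face (cis-fused decalin), or hydrogen may be lost from C7 or C9 instead of C17. The fallback generates the same radical from a tertiary bromide with cobalt; it sets out from 15 and comes back at 17. Me2BBr (CH2Cl2, −78 °C) should open the epoxide at its tertiary carbon to give methyl (1R,2S)-3-bromo-2-[(3E)-6-chloro-3-methylhex-3-en-1-yl]-3-(hydroxymethyl)cyclohexane-1-carboxylate F1. The monovalent cobalt species formed from Co(dmgH)2(py)Cl and Zn dust (MeCN, visible light) should reduce the tertiary bromide to the C10 radical. After 6-endo closure the tertiary C8 radical is captured by divalent cobalt and loses a C17 hydrogen by dehydrocobaltation, which gives 17 (cobaloxime-mediated radical cyclisation–elimination).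

Step 11. Deprotonation of the hindered axial C4–H next to the angular alkoxide may be incomplete, methylation may occur partly from the β face, and the alkoxide may attack the ester (lactone formation) or the chloroethyl arm before it is acylated. The fallback moves the methylation ahead of ring closure; it sets out from 14 and comes back at 20. Kinetic enolisation at C1 and silylation (LiN(iPr)2, TMSCl, THF, −78 °C) should give methyl (1R,2S)-2-[(3E)-6-chloro-3-methylhex-3-en-1-yl]-3-[(trimethylsilyl)oxy]cyclohex-3-ene-1-carboxylate F2, in which C10 is sp2 and C5 can no longer epimerise. The ester enolate (LiN(iPr)2) is then methylated by MeI anti to the C5 chain, which allylic strain holds axial, to give methyl (1S,2S)-2-[(3E)-6-chloro-3-methylhex-3-en-1-yl]-1-methyl-3-[(trimethylsilyl)oxy]cyclohex-3-ene-1-carboxylate F3. Aqueous acid releases methyl (1S,2S)-2-[(3E)-6-chloro-3-methylhex-3-en-1-yl]-1-methyl-3-oxocyclohexane-1-carboxylate F4, and Corey–Chaykovsky epoxidation gives methyl (4S,5S)-4-[(3E)-6-chloro-3-methylhex-3-en-1-yl]-5-methyl-1-oxaspiro[2.5]octane-5-carboxylate F5. The titanocene cyclisation under the conditions of step 10, now with an axial ester on C4 that blocks the β face of the C10 radical, should give methyl (1S,4aS,5S,8aR)-5-(2-chloroethyl)-1-methyl-6-methylidene-4a-{[(trimethylsilyl)oxy]methyl}decahydronaphthalene-1-carboxylate F6 and, after acidic work-up, methyl (1S,4aS,5S,8aR)-5-(2-chloroethyl)-4a-(hydroxymethyl)-1-methyl-6-methylidenedecahydronaphthalene-1-carboxylate F7. F7 is acetylated at once (Ac2O, pyridine, DMAP) to 20.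

Step 13. Zinc insertion may be slow or the alkylzinc may be protonated, the alkylpalladium may undergo β-hydride elimination, and the bromobutenolide may be consumed by conjugate addition or ring opening. The fallback replaces the cross-coupling by enolate alkylation and sulfoxide elimination; it sets out from 21 and comes back at 24. The lithium enolate of purchasable 3-(phenylsulfanyl)oxolan-2-one (LiN(SiMe3)2, THF/DMPU, −78 → 0 °C) is alkylated by iodide 21 to give methyl (1S,4aS,5S,8aR)-4a-(acetoxymethyl)-1-methyl-6-methylidene-5-{2-[2-oxo-3-(phenylsulfanyl)oxolan-3-yl]ethyl}decahydronaphthalene-1-carboxylate F8. Oxidation at sulfur (NaIO4, MeOH/H2O) gives methyl (1S,4aS,5S,8aR)-4a-(acetoxymethyl)-5-{2-[3-(benzenesulfinyl)-2-oxooxolan-3-yl]ethyl}-1-methyl-6-methylidenedecahydronaphthalene-1-carboxylate F9. Thermolysis (toluene, 110 °C) eliminates the sulfoxide into the lactone ring and gives 24.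

**Further compounds**

F1 | step 10 | methyl (1R,2S)-3-bromo-2-[(3E)-6-chloro-3-methylhex-3-en-1-yl]-3-(hydroxymethyl)cyclohexane-1-carboxylate | ClCC/C=C(C)/CC[C@@H]1C(Br)(CO)CCC[C@H]1C(=O)OC
F2 | step 11 | methyl (1R,2S)-2-[(3E)-6-chloro-3-methylhex-3-en-1-yl]-3-[(trimethylsilyl)oxy]cyclohex-3-ene-1-carboxylate | ClCC/C=C(C)/CC[C@@H]1C(O[Si](C)(C)C)=CCC[C@H]1C(=O)OC
F3 | step 11 | methyl (1S,2S)-2-[(3E)-6-chloro-3-methylhex-3-en-1-yl]-1-methyl-3-[(trimethylsilyl)oxy]cyclohex-3-ene-1-carboxylate | ClCC/C=C(C)/CC[C@@H]1C(O[Si](C)(C)C)=CCC[C@]1(C)C(=O)OC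
F4 | step 11 | methyl (1S,2S)-2-[(3E)-6-chloro-3-methylhex-3-en-1-yl]-1-methyl-3-oxocyclohexane-1-carboxylate | ClCC/C=C(C)/CC[C@@H]1C(=O)CCC[C@]1(C)C(=O)OC
F5 | step 11 | methyl (4S,5S)-4-[(3E)-6-chloro-3-methylhex-3-en-1-yl]-5-methyl-1-oxaspiro[2.5]octane-5-carboxylate | ClCC/C=C(C)/CC[C@@H]1C2(CO2)CCC[C@]1(C)C(=O)OC
F6 | step 11 | methyl (1S,4aS,5S,8aR)-5-(2-chloroethyl)-1-methyl-6-methylidene-4a-{[(trimethylsilyl)oxy]methyl}decahydronaphthalene-1-carboxylate | C=C1CC[C@@H]2[C@](CO[Si](C)(C)C)(CCC[C@]2(C)C(=O)OC)[C@H]1CCCl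
F7 | step 11 | methyl (1S,4aS,5S,8aR)-5-(2-chloroethyl)-4a-(hydroxymethyl)-1-methyl-6-methylidenedecahydronaphthalene-1-carboxylate | C=C1CC[C@@H]2[C@](CO)(CCC[C@]2(C)C(=O)OC)[C@H]1CCCl
F8 | step 13 | methyl (1S,4aS,5S,8aR)-4a-(acetoxymethyl)-1-methyl-6-methylidene-5-{2-[2-oxo-3-(phenylsulfanyl)oxolan-3-yl]ethyl}decahydronaphthalene-1-carboxylate | C=C1CC[C@@H]2[C@](COC(C)=O)(CCC[C@]2(C)C(=O)OC)[C@H]1CCC1(Sc2ccccc2)CCOC1=O
F9 | step 13 | methyl (1S,4aS,5S,8aR)-4a-(acetoxymethyl)-5-{2-[3-(benzenesulfinyl)-2-oxooxolan-3-yl]ethyl}-1-methyl-6-methylidenedecahydronaphthalene-1-carboxylate | C=C1CC[C@@H]2[C@](COC(C)=O)(CCC[C@]2(C)C(=O)OC)[C@H]1CCC1(S(=O)c2ccccc2)CCOC1=O
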